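I counted time in these flasks against how fast each one began.

| setting | dusk | midnight | dawn | summer | winter |
|---|---|---|---|---|---|
| Q | 200 mM | 100 mM | 200 mM | 300 mM | 600 mM |
| L | 300 mM | 200 mM | 600 mM | 300 mM | 300 mM |
| Z | 6.00 mM | 6.00 mM | 6.00 mM | 6.00 mM | 12.0 mM |
| time |  |  |  |  | 25 min |

- dusk run (time / min: [X] / mM): 0.90: 10.1; 2.7: 29.9; 5.2: 51.6; 8.2: 77.2; 12: 103.7; 16: 126.6; 20: 143.8; 25: 160.4
- midnight run (time / min: [X] / mM): 0.90: 12.6; 2.7: 30.7; 5.2: 52.2; 8.2: 69.6; 12: 83.2; 16: 92.1; 20: 96.4; 25: 97.3
- dawn run (time / min: [X] / mM): 0.90: 16.6; 2.7: 40.8; 5.2: 75.1; 8.2: 110.0; 12: 142.3; 16: 164.7; 20: 180.6; 25: 190.5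
- summer run (time / min: [X] / mM): 0.90: 7.9; 2.7: 22.7; 5.2: 42.3; 8.2: 66.2; 12: 90.7; 16: 110.2; 20: 130.1; 25: 153.6

(each reading ± 1 mM)

- reaction order in [Q] at the outset, round the charge of the dusk run, defined at two percent of the Q turned into X (one fixed amount of X, the same in the runs compared)
- reaction order in [L] at the outset, round the charge of the dusk run, defined at two percent of the Q turned into X
- the midnight run starts with 100 mM less of Q and of L than the dusk run, and with no X. Compared where both hold the same amount of Q, once fifteen percent of what the midnight run was charged with has turned into X, is the midnight run faster, slower or alike (within a tenth)?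
- X in the winter run at 25 min, as a share of the Q charged
- which of these the readings show (nothing beyond the main steps / the product kills the catalyst / the catalyst dies in pairs / the product binds the second partner / the product ties up the catalyst)

- Overall: Q + L -> X, with Z as catalyst.
- Constant volume, constant temperature.
- A reading of a species includes what of it is bound.
- "The second partner" is L.
- An order is taken over about fifteen percent of the charge, up and down.

As fresh rate I took the X of the second reading over its time: 11.1 mM/min in the dusk run, 11.4 mM/min in the midnight run, 15.1 mM/min in the dawn run and 8.41 mM/min in the summer run. The winter run has the [L] of the dusk run but 600 mM of Q, so I first asked for its fresh rate at the old 6.00 mM of Z, and I went two ways. One way used the dusk and summer runs: they give an order in [Q] of −0.679, and stretched that far it gives 5.25 mM/min. The other way used the midnight and dawn runs. I called drag the square root of [Q][L] over the rate, with the dusk run as unity, which gave 0.570 for the midnight run and 1.21 for the dawn run. The dawn run priced L, the rest of the midnight gap priced Q, and a straight sum put the winter drag at 2.44, hence 5.58 mM/min. Apart from the shared dusk run these rest on different readings, and they parted by 0.330 mM/min, so I trusted their mean, 5.41 mM/min.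

The dusk, midnight, dawn and summer runs each held 6.00 mM of Z, so they could not test the power of the catalyst. I bet on the square, since a squared sum in the denominator is what two partners give when each sits on its own Z. That multiplied the rate by 4.00, to 21.7 mM/min.

L is the limiting reagent in the winter run, with 300 mM against 600 mM of Q. The fresh clock, the charge of the limiting reagent over the fresh rate, is then 13.9 min for the winter run, and its 25 min are 1.80 clocks. The midnight run, whose L stood at twice its limiting Q, has a clock of 8.79 min. It had reached 1.82 clocks at 16 min, with 92.1% of its Q turned. The same share of the winter L gives 276 mM of X, which is 46.1% of the winter Q.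

The forecast gave −0.6 and 0.6 for the orders, faster for the midnight comparison, the product ties up the catalyst for the readings, and 28% for the winter run, below my figure. Its winter figure came from “assuming rate ∝ Z”, the first power of Z where I took the square.

The flask gave orders of −0.56 in [Q] and 0.66 in [L] at the outset. The midnight run was faster than the dusk run, with a rate ratio of 2.0 where both held the same amount of Q, and the readings show that the product ties up the catalyst. The winter run gave 41.2%, above the forecast and below my figure.

    Z + Q ⇌ ZQ, settled at all times (83.70 /M)
    Z + L ⇌ ZL, settled at all times (12.20 /M)
    ZQ + ZL → X + 2 Z (2346 /M/min)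
    Z + X ⇌ ZX, settled at all times (45.60 /M)

In these equations the step that makes X takes one ZQ and one ZL together. The winter X of 247 mM was 82.4% of the L charged, reached at 1.80 fresh clocks. The dawn run has a fresh clock of 13.2 min, and it turned a quarter of its Q into X at 3.26 min, which is 0.247 of that clock.

(The data are simulated on assumed constants.)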